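## Structural features

The target is a dihydrochalcone in which ring A, a phloroglucinol nucleus, is tied through a C(=O)–CH2–CH2 chain to ring B, a catechol. Ring A is fused along C5a–C9a to a 2,5-dihydrooxepine (O1, C2H2, C3(CH3)=C4H, C5H2), so a four-carbon isoprenoid unit bridges one phloroglucinol oxygen (O1 on C9a) and the adjacent ring carbon C5a, while the other two oxygens remain as the C6 and C8 hydroxyls that flank and chelate the C7 ketone. There is no stereocentre, hence no neighbouring stereocentres to relate; the only stereochemical element is the C3=C4 alkene, which the seven-membered ring holds cis. The fragile groups are the catechol (oxidation, competing nucleophile), the O1–C2 allyl aryl ether (ionised by acid or by zerovalent palladium, Claisen-prone on heating), the trisubstituted alkene (rules out hydrogenolysis and strong acid) and the electron-rich ring A (over-alkylation). The real difficulty is constitutional: the methyl group must sit on C3, next to the O1–CH2 carbon and not on C4, and the carbon bridge must enter ring A at a defined position relative to the acyl group. The plan exploits the fact that O1 on C9a is para to the acyl-bearing C7, so that in an acylphloroglucinol alkylated on its para oxygen the two ortho carbons C5a and C9 are exchanged by the mirror plane through C7 and C9a, and a bond from the side chain to either one gives the same 1-benzoxepine.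

## Logic of the disconnections

**14 to 13.** No skeletal bond is cut; the two catechol O–H bonds of 14 are traded for the two C–O bonds of a diphenylmethylene ketal in 13. The reason is that a free catechol would compete as an oxygen nucleophile in the etherification and in the palladium step. The ketal closes only on a 1,2-diphenol, so it tells ring B from ring A without any protection of the three ring A hydroxyls. The demand on the forward step is a ketal cleavage mild enough for an allyl aryl ether and a trisubstituted alkene, which excludes hydrogenolysis and points to warm dilute acetic acid.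

**13 to 11.** The cut is C5–C5a, the one skeletal bond the oxepine still needs once O1–C2 exists. Cutting here exposes a ring A that is symmetric about the C7–C9a axis and an allyl electrophile that a palladium catalyst can generate without added base. The gain is the ring and the last C–C bond in one operation, with no choice of position on ring A. The demands are carbon rather than oxygen attack, reaction at the unsubstituted allyl terminus, a Z alkene so that the tether is anti in the allyl complex, both ortho phenols free, and a leaving group that delivers its own base.

**11 to 10 to 9.** Only the oxygen substituent on C5 changes: carbonate back to alcohol, alcohol back to silyl ether. The silyl ether lets the C5 oxygen travel through the etherification in masked form. The demand is that the carbonate be put on the aliphatic hydroxyl of 10 in the presence of two phenols, which rests on their hydrogen bonding to the ketone.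

**9 to 4 and 8.** The cut is O1–C2. It separates the complete dihydrochalcone from the four-carbon unit and uses the one ring A hydroxyl that is neither chelated nor hindered. The gain is convergence. The demand is etherification at the para oxygen only, by direct substitution at C2 without allylic transposition and without loss of the Z geometry.

**8 to 7 to 5 and 6.** The cut is the C3=C4 double bond (after adjusting C2 from alcohol to ester). Making the alkene by olefination fixes by construction which end of the four-carbon unit carries the methyl group, because the methyl arrives with the ester carbon in 6 and the silyloxy carbon arrives with 5. The demand is a Z-selective olefination giving a trisubstituted enoate, and a reduction that does not isomerise it.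

**4 to 3 to 1 and 2.** The ketal C–O bonds are cut first, then the C7–C(=O) bond. The three ring positions of 1 are equivalent, so the acylation has no regiochemical issue and both partners are used unprotected. The demand is monoacylation of 1 in the presence of the catechol of 2, and a ketalisation that touches only the 1,2-diphenol.

## Other disconnections considered

**Alternative 1:** Danheiser benzannulation. Ring A itself is dismantled along C6–C7, C8–C9 and C5a–C6. This leaves a seven-membered enol ether bearing a diazoacetyl group, 2-diazo-1-(6-methyl-4,7-dihydrooxepin-2-yl)ethan-1-one A2, and a siloxyalkyne, 2-[2-[3,4-bis(methoxymethoxy)phenyl]ethyl]-2-[2-(triisopropylsilyloxy)ethynyl]-1,3-dioxolane A3. In the forward step, irradiation of A2 would trigger a Wolff rearrangement to a vinylketene. This would add A3 in a [2+2] sense, the cyclobutenone would open (4π) and reclose (6π), and tautomerisation would give the phenol A1, with the free hydroxyl at C6, the silyl ether at C8 and the masked acyl chain at C7.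
- In its favour: the pericyclic sequence dictates the substitution of all six ring A positions. The two phenolic oxygens emerge differentiated. The oxepine with its methyl group exists before the arene, so neither the C3-versus-C5 question nor the oxygen-versus-carbon question of an allylation arises. On these points of selectivity it is the better plan.
- Against it here: A2 is a skipped dienyl enol ether. It is acid-labile and light-sensitive in its own right, and its synthesis still requires a seven-membered ring to be built, now without the help of an aromatic nucleophile. A3 needs a ketal-bearing ynol silyl ether with a fully substituted carbon next to the alkyne, which should slow the [2+2] step. After the key step three kinds of protecting group must go (silyl ether, dioxolane, two methoxymethyl ethers), two of them with aqueous acid stronger than the chosen route needs.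
- Comparison: on structure it is more general and could differentiate the phenols if that were wanted. On mechanism it is a four-event cascade against a single ionisation and addition. On step economy the chosen plan, at nine steps from commercial materials, should be clearly shorter.

**Alternative 2:** One-carbon ring expansion. Carbon C3 is excised (bonds C2–C3 and C3–C4), leading back to 5,7-bis(methoxymethoxy)-4H-chromene A5. In the forward step, dibromocarbene from CHBr3 and KOC(CH3)3 would add to the enol ether alkene of A5 to give the cis-fused adduct 1,1-dibromo-4,6-bis(methoxymethoxy)-1,1a,7,7a-tetrahydrocyclopropa[b]chromene A6. AgOAc in methanol would then abstract bromide, and the opening allyl cation would be captured by methanol at the oxygen-bearing carbon to give the bromo acetal A4.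
- In its favour: the reagents are cheap and the ring enlargement has no entropic cost, so as a way of making the seven-membered ring it is at least as dependable as a cyclisation. The alkene position is fixed by the mode of cyclopropane opening. The bromine on C3 is an unambiguous handle for the methyl group, so on methyl regiochemistry it is the equal of the chosen plan.
- Against it here: A4 carries what the target lacks and lacks what the target has. The C2 methoxy group must be removed reductively through an oxygen-stabilised allyl cation, where hydride delivery at C4 would give the enol ether isomer. The bromide must be exchanged for methyl. The acyl chain must then be introduced at C7 of a ring in which C7 and C9 are both activated, so the symmetry that the chosen plan uses has been given up. The stereocentre at C2 of A4 is irrelevant because it is removed.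
- Comparison: the key step is two operations, but A5 must be made, at least four adjustments follow, and each carries its own selectivity question. Overall it should be longer and less certain than the chosen plan.

**Alternative 3:** Aryne insertion into a carboxylic acid. The C6–O bond and the C7–C(=O) bond are cut together, and both come from the carboxyl group of 3-[3,4-bis(methoxymethoxy)phenyl]propanoic acid A9. The arene partner is the silyl triflate 8-(methoxymethoxy)-3-methyl-7-(trimethylsilyl)-2,5-dihydro-1-benzoxepin-6-yl trifluoromethanesulfonate A8. In the forward step CsF would release the C6–C7 aryne from A8, and the carboxylate oxygen would add at C6, the carbon remote from the C8 alkoxy group that polarises the aryne. The C7 aryl anion would then take the acyl group from that oxygen to give the hydroxy ketone A7.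
- In its favour: ketone and neighbouring phenol arrive in one step from a simple acid, with no Friedel–Crafts chemistry and with regiochemistry guided by the alkoxy group. The ring B fragment enters last, which is better than the chosen plan for making analogues, and equal to it in convergence.
- Against it here: A8 is a pentasubstituted arene that already contains the oxepine. The seven-membered ring must therefore still be made, on a resorcinol-type ring whose two candidate carbons are no longer equivalent. The ortho silyl triflate then costs several further steps. In the insertion, protonation of the aryl anion would stop at the aryl ester, and the aryne sits next to the allylic, benzylic C5 hydrogens. The methoxymethyl ethers must finally be removed with acid.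
- Comparison: mechanistically elegant and equal on the final union, but it moves the ring-forming problem to a worse substrate and should be considerably longer.

Key step: step 8

Remark 1: atom-by-atom comparison of the cyclisation precursor 11, its product 13 and the target shows no constitutional or geometric inconsistency, so no structure needed correction. One point is added to the selectivity analysis: attack at the substituted allyl terminus C3 would close a five-membered ring, so it is a real competitor and not merely a hindered option.

Remark 2 (assumption): the four-carbon unit is built by Z-selective olefination and not by reduction of 3-methyl-2(5H)-furanone. The diol from that lactone has two primary allylic hydroxyls that differ only in the position of a remote methyl group, and any error in telling them apart would end as the 4-methyl isomer of the oxepine. An E contaminant from the olefination cannot change the constitution.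

Remark 3: the methyl carbonate is kept as the leaving group because it ionises under mild conditions and supplies its own base. The two ortho phenols are deliberately left free, since they provide the nucleophile.

## Route

Step 1
Reactants: 1 phloroglucinol; 2 3-(3,4-dihydroxyphenyl)propanoic acid
Product: 3 3-(3,4-dihydroxyphenyl)-1-(2,4,6-trihydroxyphenyl)propan-1-one
Conditions: BF3·OEt2 (neat), 1 (2.5 equiv), 85 °C; then H2O
Reagents that add atoms: none
Why: BF3-promoted Friedel–Crafts C-acylation of phloroglucinol by a free arylpropanoic acid, the standard entry to phloretin-type dihydrochalcones; the three ring positions of 1 are equivalent, the first acyl group deactivates the ring as its BF2 chelate so monoacylation should prevail, and the excess of the far more nucleophilic 1 should outrun cyclisation of the acid onto its own catechol ring.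

Step 2
Reactants: 3 3-(3,4-dihydroxyphenyl)-1-(2,4,6-trihydroxyphenyl)propan-1-one
Product: 4 3-(2,2-diphenyl-1,3-benzodioxol-5-yl)-1-(2,4,6-trihydroxyphenyl)propan-1-one
Conditions: Ph2CCl2 (1.3 equiv), Ph2O, 175 °C
Reagents that add atoms: dichlorodiphenylmethane, ClC(Cl)(c1ccccc1)c1ccccc1
Why: Thermal ketalisation of a catechol with dichlorodiphenylmethane; only two adjacent hydroxyls can close the five-membered 1,3-benzodioxole, so the meta-related ring A hydroxyls, further deactivated by the chelated ketone, should stay free.

Step 3
Reactants: 5 2-[tert-butyl(dimethyl)silyl]oxyacetaldehyde; 6 ethyl 2-[bis(2,2,2-trifluoroethoxy)phosphoryl]propanoate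
Product: 7 ethyl (Z)-4-[tert-butyl(dimethyl)silyl]oxy-2-methylbut-2-enoate
Conditions: KN(SiMe3)2, 18-crown-6, THF, −78 °C
Reagents that add atoms: none
Why: Still–Gennari olefination; the electron-poor bis(trifluoroethyl) phosphonate with a dissociated potassium counter-ion eliminates from the kinetic adduct, which should place the ester cis to the CH2OSi group, and the constitution of the four-carbon unit is fixed by which partner carries the methyl group.

Step 4
Reactants: 7 ethyl (Z)-4-[tert-butyl(dimethyl)silyl]oxy-2-methylbut-2-enoate
Product: 8 (Z)-4-[tert-butyl(dimethyl)silyl]oxy-2-methylbut-2-en-1-ol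
Conditions: i-Bu2AlH (2.5 equiv), CH2Cl2, −78 °C; aq. potassium sodium tartrate (KNaC4H4O6)
Reagents that add atoms: none
Why: 1,2-Reduction of a conjugated ester by i-Bu2AlH at low temperature gives the allylic alcohol without touching the silyl ether or isomerising the Z alkene; reducing before any desilylation avoids the lactonisation open to a Z γ-hydroxy enoate.

Step 5
Reactants: 4 3-(2,2-diphenyl-1,3-benzodioxol-5-yl)-1-(2,4,6-trihydroxyphenyl)propan-1-one; 8 (Z)-4-[tert-butyl(dimethyl)silyl]oxy-2-methylbut-2-en-1-ol
Product: 9 1-[4-[(Z)-4-[tert-butyl(dimethyl)silyl]oxy-2-methylbut-2-enoxy]-2,6-dihydroxyphenyl]-3-(2,2-diphenyl-1,3-benzodioxol-5-yl)propan-1-one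
Conditions: PPh3, DIAD, THF, 0 °C → rt
Reagents that add atoms: none
Why: Mitsunobu etherification; of the three ring A hydroxyls only the one para to the ketone is unchelated and it is also the most acidic, so it alone should displace the primary alkoxyphosphonium ion of 8 by direct SN2 substitution, leaving the alkene geometry untouched.

Step 6
Reactants: 9 1-[4-[(Z)-4-[tert-butyl(dimethyl)silyl]oxy-2-methylbut-2-enoxy]-2,6-dihydroxyphenyl]-3-(2,2-diphenyl-1,3-benzodioxol-5-yl)propan-1-one
Product: 10 1-[2,6-dihydroxy-4-[(Z)-4-hydroxy-2-methylbut-2-enoxy]phenyl]-3-(2,2-diphenyl-1,3-benzodioxol-5-yl)propan-1-one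
Conditions: HF·pyridine, THF–pyridine, 0 °C → rt
Reagents that add atoms: none
Why: Fluoride-induced cleavage of a primary silyl ether; buffered HF·pyridine should leave the ketal, the allyl aryl ether and the phenols untouched.

Step 7
Reactants: 10 1-[2,6-dihydroxy-4-[(Z)-4-hydroxy-2-methylbut-2-enoxy]phenyl]-3-(2,2-diphenyl-1,3-benzodioxol-5-yl)propan-1-one
Product: 11 (Z)-4-[3,5-dihydroxy-4-[3-(2,2-diphenyl-1,3-benzodioxol-5-yl)propanoyl]phenoxy]-3-methylbut-2-en-1-yl methyl carbonate
Conditions: ClCO2Me (1.1 equiv), pyridine, CH2Cl2, −20 °C
Reagents that add atoms: methyl chloroformate, COC(=O)Cl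
Why: O-Acylation of a primary allylic alcohol by a chloroformate; at low temperature with one equivalent of reagent the unhindered aliphatic hydroxyl should react ahead of the two phenols, which are hydrogen-bonded to the ketone, flanked by the acyl group and weakly nucleophilic without a strong base.

Step 8
Reactants: 11 (Z)-4-[3,5-dihydroxy-4-[3-(2,2-diphenyl-1,3-benzodioxol-5-yl)propanoyl]phenoxy]-3-methylbut-2-en-1-yl methyl carbonate
Product: 13 1-(6,8-dihydroxy-3-methyl-2,5-dihydro-1-benzoxepin-7-yl)-3-(2,2-diphenyl-1,3-benzodioxol-5-yl)propan-1-one, via dienone tautomer 12 (not isolated)
Conditions: Pd(PPh3)4 (5 mol %), degassed THF (0.005 M), 40 °C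
Reagents that add atoms: none
Why: Zerovalent palladium ionises the allylic carbonate with inversion to a cationic η3-allyl complex over C3–C4–C5 in which, because the alkene of 11 is Z, the CH2–O1 arm is anti at C3; loss of CO2 leaves methoxide, which deprotonates a ring A phenol. The phenoxide then attacks through its ortho carbon C5a at the unsubstituted terminus C5 on the face away from palladium, giving dienone 12, which regains aromaticity by tautomerisation to 13. The closest known reaction types are the Tsuji–Trost C-allylation of phloroglucinols and the intramolecular Friedel–Crafts-type allylic alkylation of phenols. The oxepine closes in the 7-endo mode with respect to the allyl unit (bond to the distal terminus, alkene left inside the ring), which the anti arm makes geometrically easy and which gives the cis ring alkene directly. No stereocentre is created in 13, since the sp3 centre at C5a of 12 disappears on enolisation. The step needs carbon over oxygen attack and C5 over C3 attack, while the choice of ortho carbon is moot because C5a and C9 are symmetry-equivalent; oxygen attack within the molecule would require a meta-bridged nine-membered ring, and intermolecular O-allylation is disfavoured by dilution and is reversible under the catalyst whereas C–C bond formation is not. Attack at C3 would be a 5-exo closure to a 3-methyl-3-vinyl-2,3-dihydrobenzofuran; it is opposed by the fully substituted terminus (a quaternary benzylic carbon pressed against the C6 hydroxyl) and by the short O1–C2 tether, which cannot easily bring C3 over the π face at C5a. The free phenols on both sides of the ketone supply the nucleophile, the ketal is inert to palladium and methoxide, and the carbonate delivers exactly one equivalent of base.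

Step 9
Reactants: 13 1-(6,8-dihydroxy-3-methyl-2,5-dihydro-1-benzoxepin-7-yl)-3-(2,2-diphenyl-1,3-benzodioxol-5-yl)propan-1-one
Product: 14 1-(6,8-dihydroxy-3-methyl-2,5-dihydro-1-benzoxepin-7-yl)-3-(3,4-dihydroxyphenyl)propan-1-one
Conditions: AcOH–H2O (4:1), 90 °C
Reagents that add atoms: none
Why: Acid-catalysed hydrolysis of the diphenylmethylene ketal through its doubly benzylic, oxygen-stabilised cation releases benzophenone; dilute acetic acid is too weak to protonate the trisubstituted alkene (its tertiary cation would be destabilised by the β-oxygen) or to ionise the O1–C2 ether at a useful rate, so the dihydrooxepine should survive.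

## Compound list

1 | phloroglucinol | Oc1cc(O)cc(O)c1 | starting material
2 | 3-(3,4-dihydroxyphenyl)propanoic acid | OC(=O)CCc1ccc(O)c(O)c1 | starting material
3 | 3-(3,4-dihydroxyphenyl)-1-(2,4,6-trihydroxyphenyl)propan-1-one | O=C(CCc1ccc(O)c(O)c1)c1c(O)cc(O)cc1O | intermediate
4 | 3-(2,2-diphenyl-1,3-benzodioxol-5-yl)-1-(2,4,6-trihydroxyphenyl)propan-1-one | O=C(CCc1ccc2OC(c3ccccc3)(c3ccccc3)Oc2c1)c1c(O)cc(O)cc1O | intermediate
5 | 2-[tert-butyl(dimethyl)silyl]oxyacetaldehyde | CC(C)(C)[Si](C)(C)OCC=O | starting material
6 | ethyl 2-[bis(2,2,2-trifluoroethoxy)phosphoryl]propanoate | CCOC(=O)C(C)P(=O)(OCC(F)(F)F)OCC(F)(F)F | starting material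
7 | ethyl (Z)-4-[tert-butyl(dimethyl)silyl]oxy-2-methylbut-2-enoate | CCOC(=O)/C(C)=C\CO[Si](C)(C)C(C)(C)C | intermediate
8 | (Z)-4-[tert-butyl(dimethyl)silyl]oxy-2-methylbut-2-en-1-ol | OC/C(C)=C\CO[Si](C)(C)C(C)(C)C | intermediate
9 | 1-[4-[(Z)-4-[tert-butyl(dimethyl)silyl]oxy-2-methylbut-2-enoxy]-2,6-dihydroxyphenyl]-3-(2,2-diphenyl-1,3-benzodioxol-5-yl)propan-1-one | CC(C)(C)[Si](C)(C)OC/C=C(C)\COc1cc(O)c(C(=O)CCc2ccc3OC(c4ccccc4)(c4ccccc4)Oc3c2)c(O)c1 | intermediate
10 | 1-[2,6-dihydroxy-4-[(Z)-4-hydroxy-2-methylbut-2-enoxy]phenyl]-3-(2,2-diphenyl-1,3-benzodioxol-5-yl)propan-1-one | OC/C=C(C)\COc1cc(O)c(C(=O)CCc2ccc3OC(c4ccccc4)(c4ccccc4)Oc3c2)c(O)c1 | intermediate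
11 | (Z)-4-[3,5-dihydroxy-4-[3-(2,2-diphenyl-1,3-benzodioxol-5-yl)propanoyl]phenoxy]-3-methylbut-2-en-1-yl methyl carbonate | COC(=O)OC/C=C(C)\COc1cc(O)c(C(=O)CCc2ccc3OC(c4ccccc4)(c4ccccc4)Oc3c2)c(O)c1 | intermediate
12 | 3-(2,2-diphenyl-1,3-benzodioxol-5-yl)-1-(8-hydroxy-3-methyl-6-oxo-2,5,5a,6-tetrahydro-1-benzoxepin-7-yl)propan-1-one (racemic at C5a, transient) | CC1=CCC2C(=O)C(C(=O)CCc3ccc4OC(c5ccccc5)(c5ccccc5)Oc4c3)=C(O)C=C2OC1 | intermediate
13 | 1-(6,8-dihydroxy-3-methyl-2,5-dihydro-1-benzoxepin-7-yl)-3-(2,2-diphenyl-1,3-benzodioxol-5-yl)propan-1-one | CC1=CCc2c(cc(O)c(C(=O)CCc3ccc4OC(c5ccccc5)(c5ccccc5)Oc4c3)c2O)OC1 | intermediate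
14 | 1-(6,8-dihydroxy-3-methyl-2,5-dihydro-1-benzoxepin-7-yl)-3-(3,4-dihydroxyphenyl)propan-1-one | CC1=CCc2c(cc(O)c(C(=O)CCc3ccc(O)c(O)c3)c2O)OC1 | target

## Step count and least certain steps

Total step count: 9. Longest linear sequence: 7 (steps 1, 2, 5, 6, 7, 8, 9); steps 3 and 4 prepare the side chain in parallel.

**Step 8 (key step).**
- What may go wrong: closure onto the substituted terminus C3, which forms a five-membered ring and is kinetically favoured by ring size even though it builds a quaternary carbon.
- Also possible: intermolecular allylation leading to oligomers if ring closure is slow, β-hydride loss from the allyl complex to a diene, and ionisation of the O1–C2 aryl ether by the catalyst, which would scramble the position of the methyl group.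
- Fallback: this sets out from 4 and returns at 13, and it forms the ring alkene by metathesis instead of the C5–C5a bond by allylation.
  - Alkylation of the para hydroxyl of 4 with allyl bromide and K2CO3 in acetone should give the allyl ether 1-[2,6-dihydroxy-4-(prop-2-enoxy)phenyl]-3-(2,2-diphenyl-1,3-benzodioxol-5-yl)propan-1-one F1.
  - Aromatic Claisen rearrangement (N,N-diethylaniline, 190 °C) should move the allyl group to an ortho carbon, either of which gives the same C-allyl triol 3-(2,2-diphenyl-1,3-benzodioxol-5-yl)-1-[2,4,6-trihydroxy-3-(prop-2-enyl)phenyl]propan-1-one F2.
  - Mitsunobu etherification of the regenerated para hydroxyl with 2-methylprop-2-en-1-ol should give the diene 1-[2,6-dihydroxy-4-(2-methylprop-2-enoxy)-3-(prop-2-enyl)phenyl]-3-(2,2-diphenyl-1,3-benzodioxol-5-yl)propan-1-one F3.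
  - Ring-closing metathesis with the second-generation Grubbs catalyst RuCl2(=CHPh)(H2IMes)(PCy3) in warm toluene should then close the trisubstituted ring alkene and give 13.

**Step 7.**
- What may go wrong: loss of chemoselectivity, with methoxycarbonylation of a phenol competing with that of the allylic alcohol, because only one of the two ortho hydroxyls can be hydrogen-bonded to the ketone at a time.
- Fallback: this sets out from 10 and returns at 11, and it replaces selective acylation by exhaustive acylation and selective deacylation.
  - Excess ClCO2Me with triethylamine and catalytic 4-dimethylaminopyridine should give the tris(carbonate) (Z)-4-[3,5-bis(methoxycarbonyloxy)-4-[3-(2,2-diphenyl-1,3-benzodioxol-5-yl)propanoyl]phenoxy]-3-methylbut-2-en-1-yl methyl carbonate F4.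
  - Brief treatment with NH3 in methanol at 0 °C should then cleave only the two aryl carbonates, whose leaving group is an acidic acylphenoxide, and leave the dialkyl carbonate of 11 intact.

**Step 5.**
- What may go wrong: etherification of a second hydroxyl or of the wrong one, attack with allylic transposition, or sluggish activation of the alcohol leaving unreacted 4.
- Fallback: this sets out from 8 and returns at 9, using a preformed electrophile in a Williamson etherification.
  - CBr4 and PPh3 should convert 8 into the allylic bromide [(Z)-4-bromo-3-methylbut-2-enoxy](tert-butyl)dimethylsilane F5.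
  - F5 should then alkylate the most acidic, para hydroxyl of 4 with one equivalent of K2CO3 in acetone at room temperature to give 9.

**Step 9.**
- What may go wrong: slow ketal hydrolysis, giving time for acid-promoted hydration or migration of the ring alkene or for ionisation of the allyl aryl ether.
- Fallback: this sets out from 13 and returns at 14, and it makes no new compound (entry F0).
  - The ketal is removed without water or heat by exchange with propane-1,3-dithiol under BF3·OEt2 in CH2Cl2 at −20 °C, which transfers the diphenylmethylene unit to sulfur.
  - The chelated, hindered aryl ketone should not form a dithioketal under these conditions.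

## Further compounds

F1 | step 8 | 1-[2,6-dihydroxy-4-(prop-2-enoxy)phenyl]-3-(2,2-diphenyl-1,3-benzodioxol-5-yl)propan-1-one | C=CCOc1cc(O)c(C(=O)CCc2ccc3OC(c4ccccc4)(c4ccccc4)Oc3c2)c(O)c1
F2 | step 8 | 3-(2,2-diphenyl-1,3-benzodioxol-5-yl)-1-[2,4,6-trihydroxy-3-(prop-2-enyl)phenyl]propan-1-one | C=CCc1c(O)cc(O)c(C(=O)CCc2ccc3OC(c4ccccc4)(c4ccccc4)Oc3c2)c1O
F3 | step 8 | 1-[2,6-dihydroxy-4-(2-methylprop-2-enoxy)-3-(prop-2-enyl)phenyl]-3-(2,2-diphenyl-1,3-benzodioxol-5-yl)propan-1-one | C=CCc1c(OCC(C)=C)cc(O)c(C(=O)CCc2ccc3OC(c4ccccc4)(c4ccccc4)Oc3c2)c1O
F4 | step 7 | (Z)-4-[3,5-bis(methoxycarbonyloxy)-4-[3-(2,2-diphenyl-1,3-benzodioxol-5-yl)propanoyl]phenoxy]-3-methylbut-2-en-1-yl methyl carbonate | COC(=O)OC/C=C(C)\COc1cc(OC(=O)OC)c(C(=O)CCc2ccc3OC(c4ccccc4)(c4ccccc4)Oc3c2)c(OC(=O)OC)c1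
F5 | step 5 | [(Z)-4-bromo-3-methylbut-2-enoxy](tert-butyl)dimethylsilane | BrC/C(C)=C\CO[Si](C)(C)C(C)(C)C
F0 | step 9 | none | none
A1 | alternative 1 | 7-[2-[2-[3,4-bis(methoxymethoxy)phenyl]ethyl]-1,3-dioxolan-2-yl]-3-methyl-8-(triisopropylsilyloxy)-2,5-dihydro-1-benzoxepin-6-ol | CC1=CCc2c(cc(O[Si](C(C)C)(C(C)C)C(C)C)c(C3(CCc4ccc(OCOC)c(OCOC)c4)OCCO3)c2O)OC1
A2 | alternative 1 | 2-diazo-1-(6-methyl-4,7-dihydrooxepin-2-yl)ethan-1-one | CC1=CCC=C(C(=O)C=[N+]=[N-])OC1
A3 | alternative 1 | 2-[2-[3,4-bis(methoxymethoxy)phenyl]ethyl]-2-[2-(triisopropylsilyloxy)ethynyl]-1,3-dioxolane | CC(C)[Si](C(C)C)(C(C)C)OC#CC1(CCc2ccc(OCOC)c(OCOC)c2)OCCO1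
A4 | alternative 2 | 3-bromo-2-methoxy-6,8-bis(methoxymethoxy)-2,5-dihydro-1-benzoxepine (racemic, one enantiomer drawn) | CO[C@H]1Oc2cc(OCOC)cc(OCOC)c2CC=C1Br
A5 | alternative 2 | 5,7-bis(methoxymethoxy)-4H-chromene | COCOc1cc(OCOC)c2CC=COc2c1
A6 | alternative 2 | 1,1-dibromo-4,6-bis(methoxymethoxy)-1,1a,7,7a-tetrahydrocyclopropa[b]chromene (racemic, cis-fused, one enantiomer drawn) | COCOc1cc(OCOC)c2C[C@H]3[C@@H](Oc2c1)C3(Br)Br
A7 | alternative 3 | 3-[3,4-bis(methoxymethoxy)phenyl]-1-[6-hydroxy-8-(methoxymethoxy)-3-methyl-2,5-dihydro-1-benzoxepin-7-yl]propan-1-one | CC1=CCc2c(cc(OCOC)c(C(=O)CCc3ccc(OCOC)c(OCOC)c3)c2O)OC1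
A8 | alternative 3 | 8-(methoxymethoxy)-3-methyl-7-(trimethylsilyl)-2,5-dihydro-1-benzoxepin-6-yl trifluoromethanesulfonate | COCOc1cc2OCC(C)=CCc2c(OS(=O)(=O)C(F)(F)F)c1[Si](C)(C)C
A9 | alternative 3 | 3-[3,4-bis(methoxymethoxy)phenyl]propanoic acid | COCOc1ccc(CCC(=O)O)cc1OCOC
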